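**Plan**

1. Ring names: ring A is the 4-hydroxyphenyl ring; ring B is the stilbene resorcinol ring fused to the first dihydrofuran (O1, C2, C3, C3a, C7a); ring C is the aryl group on C2, fused to the second dihydrofuran (O1', C2', C3', C3a', C7a'); ring D is the 2,4-dihydroxyphenyl group on C2'.
2. Retrosynthesis: remove six methyl ethers and three triflates; cut O1'–C7a' and C3a'–C3' (ring C aryne plus stilbene oxide 20); then cut O1–C7a and C3a–C3 (ring B aryne plus stilbene oxide 16).
3. Forward: three stilbenes arise by Horner–Wadsworth–Emmons olefination and two are epoxidised. The ring B aryne is inserted into oxirane 16 to close the first dihydrofuran. The o-iodoaryl triflate kept on ring C then becomes the ring C aryne and is inserted into oxirane 20 to close the second.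
4. Enabling feature: the oxygen on C4 of ring B, next to ring-fusion carbon C3a, makes the C3a≡C7a aryne a 3-alkoxyaryne, so an oxygen nucleophile adds at C7a and the carbanion appears at C3a (likewise the oxygen on C4' of ring C). Rings C and D are carried as electron-poor aryl triflates so that each oxiranium opens at the carbon bearing the 3,5-dimethoxyphenyl group.
5. Stereochemistry: C2 and C2' come from two Shi epoxidations and are not touched afterwards; C3 and C3' are set trans to them in the ring closures.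

Key step: step 12

Assumption: 3-hydroxy-2-iodo-4-methoxybenzaldehyde (11) is taken as a purchasable building block, and the D-fructose-derived ketone of the Shi epoxidation is taken to give the (R,R)-oxiranes from these (E)-stilbenes as it does from (E)-stilbene.

Step 1
Reactants: 1 4-bromo-3,5-dimethoxybenzaldehyde; 2 diethyl (4-methoxybenzyl)phosphonate
Product: 3 (E)-2-bromo-1,3-dimethoxy-5-[2-(4-methoxyphenyl)ethenyl]benzene
Conditions: NaH, THF, 0 °C → rt
Reagents that add atoms: none
Why: Horner–Wadsworth–Emmons olefination of an aryl aldehyde with a benzylphosphonate anion, which should give the (E)-stilbene.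

Step 2
Reactants: 3 (E)-2-bromo-1,3-dimethoxy-5-[2-(4-methoxyphenyl)ethenyl]benzene
Product: 4 (E)-2-bromo-5-[2-(4-hydroxyphenyl)ethenyl]benzene-1,3-diol
Conditions: BBr3, CH2Cl2, −78 °C → rt; aq. work-up
Reagents that add atoms: none
Why: Lewis-acid cleavage of aryl methyl ethers, needed because the next step requires silyl groups on the two oxygens flanking the bromide.

Step 3
Reactants: 4 (E)-2-bromo-5-[2-(4-hydroxyphenyl)ethenyl]benzene-1,3-diol
Product: 9 (E)-3-hydroxy-5-[2-(4-hydroxyphenyl)ethenyl]-2-(trimethylsilyl)phenyl trifluoromethanesulfonate, via tris-O-silyl bromostilbene 5 (not isolated), via aryllithium 6 (not isolated), via lithium phenolate 7 (not isolated), via bis-O-silyl aryl triflate 8 (not isolated)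
Conditions: (Me3Si)2NH, THF, 65 °C, evaporate; n-BuLi, THF, −78 °C; Tf2O, −78 °C → rt; then dilute aq. citric acid, THF, rt
Reagents that add atoms: hexamethyldisilazane, C[Si](C)(C)N[Si](C)(C)C; trifluoromethanesulfonic anhydride, O=S(=O)(OS(=O)(=O)C(F)(F)F)C(F)(F)F
Why: bromine–lithium exchange on the O-silylated 2-bromoresorcinol unit triggers a retro-Brook 1,3-shift of one ortho silyl group from O to C (the two oxygens are equivalent, so the desymmetrisation is not statistical), the freed phenolate is trapped as triflate, and the labile aryl O–SiMe3 groups are hydrolysed on work-up.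

Step 4
Reactants: 9 (E)-3-hydroxy-5-[2-(4-hydroxyphenyl)ethenyl]-2-(trimethylsilyl)phenyl trifluoromethanesulfonate
Product: 10 (E)-3-methoxy-5-[2-(4-methoxyphenyl)ethenyl]-2-(trimethylsilyl)phenyl trifluoromethanesulfonate
Conditions: MeI (excess), K2CO3, acetone, 0 °C → rt
Reagents that add atoms: iodomethane, CI
Why: Williamson methylation of both phenols; with excess MeI at low temperature, alkylation of the potassium phenolate should outrun the C-to-O silyl shift that would release the aryne prematurely.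

Step 5
Reactants: 11 3-hydroxy-2-iodo-4-methoxybenzaldehyde
Product: 12 3,4-dihydroxy-2-iodobenzaldehyde
Conditions: BBr3, CH2Cl2, −78 °C → rt; aq. work-up
Reagents that add atoms: none
Why: aryl methyl ether cleavage, so that both oxygens of ring C can be carried as electron-withdrawing triflates.

Step 6
Reactants: 12 3,4-dihydroxy-2-iodobenzaldehyde
Product: 13 4-formyl-3-iodo-1,2-phenylene bis(trifluoromethanesulfonate)
Conditions: Tf2O, pyridine, CH2Cl2, 0 °C
Reagents that add atoms: trifluoromethanesulfonic anhydride, O=S(=O)(OS(=O)(=O)C(F)(F)F)C(F)(F)F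
Why: O-sulfonylation of both phenols; the iodide with the triflate next to it is the latent ring C aryne, and the second triflate is the later C4' oxygen.

Step 7
Reactants: 13 4-formyl-3-iodo-1,2-phenylene bis(trifluoromethanesulfonate); 14 diethyl (3,5-dimethoxybenzyl)phosphonate
Product: 15 (E)-4-[2-(3,5-dimethoxyphenyl)ethenyl]-3-iodo-1,2-phenylene bis(trifluoromethanesulfonate)
Conditions: NaH, THF, 0 °C (anion preformed), then 13, −20 °C → rt
Reagents that add atoms: none
Why: Horner–Wadsworth–Emmons olefination of a very electrophilic aldehyde; the preformed, non-alkoxide phosphonate anion should leave the aryl triflates intact and give the (E)-stilbene.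

Step 8
Reactants: 15 (E)-4-[2-(3,5-dimethoxyphenyl)ethenyl]-3-iodo-1,2-phenylene bis(trifluoromethanesulfonate)
Product: 16 4-[(2R,3R)-3-(3,5-dimethoxyphenyl)oxiran-2-yl]-3-iodo-1,2-phenylene bis(trifluoromethanesulfonate)
Conditions: D-fructose-derived Shi ketone (0.3 equiv), Oxone (2KHSO5·KHSO4·K2SO4), K2CO3, Bu4NHSO4, MeCN–CH2(OMe)2 / aq. Na2B4O7 buffer (pH 10.5), 0 °C
Reagents that add atoms: potassium peroxymonosulfate, [K+].[O-]S(=O)(=O)OO
Why: Shi asymmetric epoxidation; the chiral dioxirane should transfer oxygen to one face of the (E)-alkene through the spiro transition state and set both oxirane carbons as R (reagent control).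

Step 9
Reactants: 17 2,4-dihydroxybenzaldehyde
Product: 18 4-formyl-1,3-phenylene bis(trifluoromethanesulfonate)
Conditions: Tf2O, pyridine, CH2Cl2, 0 °C
Reagents that add atoms: trifluoromethanesulfonic anhydride, O=S(=O)(OS(=O)(=O)C(F)(F)F)C(F)(F)F
Why: O-sulfonylation; the two triflates protect ring D and make it electron-poor for step 13.

Step 10
Reactants: 18 4-formyl-1,3-phenylene bis(trifluoromethanesulfonate); 14 diethyl (3,5-dimethoxybenzyl)phosphonate
Product: 19 (E)-4-[2-(3,5-dimethoxyphenyl)ethenyl]-1,3-phenylene bis(trifluoromethanesulfonate)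
Conditions: NaH, THF, 0 °C (anion preformed), then 18, −20 °C → rt
Reagents that add atoms: none
Why: Horner–Wadsworth–Emmons olefination giving the (E)-stilbene, as in step 7.

Step 11
Reactants: 19 (E)-4-[2-(3,5-dimethoxyphenyl)ethenyl]-1,3-phenylene bis(trifluoromethanesulfonate)
Product: 20 4-[(2R,3R)-3-(3,5-dimethoxyphenyl)oxiran-2-yl]-1,3-phenylene bis(trifluoromethanesulfonate)
Conditions: D-fructose-derived Shi ketone (0.3 equiv), Oxone (2KHSO5·KHSO4·K2SO4), K2CO3, Bu4NHSO4, MeCN–CH2(OMe)2 / aq. Na2B4O7 buffer (pH 10.5), 0 °C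
Reagents that add atoms: potassium peroxymonosulfate, [K+].[O-]S(=O)(=O)OO
Why: Shi asymmetric epoxidation; the same ketone enantiomer as in step 8 should give the (2R,3R)-oxirane by reagent control.

Step 12
Reactants: 10 (E)-3-methoxy-5-[2-(4-methoxyphenyl)ethenyl]-2-(trimethylsilyl)phenyl trifluoromethanesulfonate; 16 4-[(2R,3R)-3-(3,5-dimethoxyphenyl)oxiran-2-yl]-3-iodo-1,2-phenylene bis(trifluoromethanesulfonate)
Product: 22 (2S,3S)-3-(3,5-dimethoxyphenyl)-2-[2-iodo-3,4-bis(trifluoromethanesulfonyloxy)phenyl]-4-methoxy-6-[(E)-2-(4-methoxyphenyl)ethenyl]-2,3-dihydro-1-benzofuran, via ring B aryne 21 (not isolated)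
Conditions: CsF, 18-crown-6, toluene–MeCN (3:1), 25 °C, slow addition of 10 (2 equiv) to 16
Reagents that add atoms: none
Why: Proposed new method: fluoride removes the silyl group of 10 and expels triflate to give the 3-methoxyaryne 21, whose C3a≡C7a bond is polarised by the C4 methoxy group so that the oxirane oxygen of 16 adds at the distal carbon (future C7a) and leaves a carbanion at C3a next to OMe; the O-aryl oxiranium cannot be displaced from the back because the leaving oxygen is tethered inside the forming ring, so its C3–O bond ionises to a benzylic cation that recombines with the neighbouring carbanion. The closest known reaction type is the formal insertion of benzyne into the benzylic C–O bond of styrene oxide to give a dihydrobenzofuran, extended here to a stereodefined 2,3-diaryloxirane and an unsymmetrical aryne. One ring closes, the five-membered dihydrofuran, by ring expansion of the oxirane through carbanion–carbocation collapse on the face the oxygen has just left (front-side closure, formally a [3+2] annulation by σ-insertion). C2 is never broken and keeps the configuration set in step 8 (2R in the oxirane becomes 2S only through the change in CIP priorities), while C3 is set trans to the C2 aryl group, both because front-side collapse of a trans-oxirane gives the trans ring and because trans-2,3-diaryl is the less strained arrangement should the cation relax first. Three selectivities are needed: aryne regiochemistry, secured by the C4 oxygen of ring B; cleavage of C3–O and not C2–O, secured by keeping ring C as a twisted, electron-poor 2-iodo-3,4-bis(triflyloxy)phenyl group that cannot stabilise a cation at C2 while the 3,5-dimethoxyphenyl group at C3 can; and capture of the aryne by the oxirane oxygen and not by fluoride, served by slow addition of 10 in a weakly nucleophilic, non-protic medium.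

Step 13
Reactants: 22 (2S,3S)-3-(3,5-dimethoxyphenyl)-2-[2-iodo-3,4-bis(trifluoromethanesulfonyloxy)phenyl]-4-methoxy-6-[(E)-2-(4-methoxyphenyl)ethenyl]-2,3-dihydro-1-benzofuran; 20 4-[(2R,3R)-3-(3,5-dimethoxyphenyl)oxiran-2-yl]-1,3-phenylene bis(trifluoromethanesulfonate)
Product: 25 (2S,3S)-2-{(2S,3S)-2-[2,4-bis(trifluoromethanesulfonyloxy)phenyl]-3-(3,5-dimethoxyphenyl)-4-(trifluoromethanesulfonyloxy)-2,3-dihydro-1-benzofuran-7-yl}-3-(3,5-dimethoxyphenyl)-4-methoxy-6-[(E)-2-(4-methoxyphenyl)ethenyl]-2,3-dihydro-1-benzofuran, via arylmagnesium chloride 23 (not isolated), via ring C aryne 24 (not isolated)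
Conditions: Me3SiCH2MgCl (1.3 equiv), 20 (4 equiv), toluene with the minimum of Et2O, −78 → 0 °C
Reagents that add atoms: none
Why: Proposed new method: iodine–magnesium exchange with the poorly nucleophilic Me3SiCH2MgCl and loss of the neighbouring triflate (a known entry to 3-(triflyloxy)arynes) gives aryne 24; the remaining triflate on C4' should direct the oxirane oxygen of 20 to the distal aryne carbon (future C7a') and the carbanion to C3a', the oxiranium should open at the carbon bearing the 3,5-dimethoxyphenyl group because the 2,4-bis(triflyloxy)phenyl group disfavours a cation at the other, C2' keeps the configuration from step 11 and C3' closes trans as in step 12; the closest known reaction type is again aryne insertion into the C–O bond of styrene oxide.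

Step 14
Reactants: 25 the protected trimer (six methyl ethers, three triflates)
Product: 26 (2S,3S)-2-{(2S,3S)-2-[2,4-bis(trifluoromethanesulfonyloxy)phenyl]-3-(3,5-dihydroxyphenyl)-4-(trifluoromethanesulfonyloxy)-2,3-dihydro-1-benzofuran-7-yl}-3-(3,5-dihydroxyphenyl)-6-[(E)-2-(4-hydroxyphenyl)ethenyl]-2,3-dihydro-1-benzofuran-4-ol
Conditions: BBr3 (excess), CH2Cl2, −78 → 0 °C; aq. work-up
Reagents that add atoms: none
Why: aryl methyl ether cleavage; the triflates are inert to BBr3 and keep rings C and D electron-poor, which should protect the two benzylic C2–O bonds from Lewis-acid ionisation.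

Step 15
Reactants: 26 the hexaphenol tris(triflate)
Product: 27 Gnetumontanin B
Conditions: Et4NOH (aq.), 1,4-dioxane, rt, argon; then 1 M HCl to pH 4
Reagents that add atoms: none
Why: hydroxide attacks sulfur of the aryl triflates (S–O cleavage) and frees the last three phenols at room temperature without touching any stereocentre; air is excluded to protect the polyphenolate.

**Compound list**

1 | 4-bromo-3,5-dimethoxybenzaldehyde | COc1cc(C=O)cc(OC)c1Br | starting material
2 | diethyl (4-methoxybenzyl)phosphonate | CCOP(=O)(Cc1ccc(OC)cc1)OCC | starting material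
3 | (E)-2-bromo-1,3-dimethoxy-5-[2-(4-methoxyphenyl)ethenyl]benzene | COc1ccc(/C=C/c2cc(OC)c(Br)c(OC)c2)cc1 | intermediate
4 | (E)-2-bromo-5-[2-(4-hydroxyphenyl)ethenyl]benzene-1,3-diol | Oc1ccc(/C=C/c2cc(O)c(Br)c(O)c2)cc1 | intermediate
5 | tris(trimethylsilyl) ether of 4 | C[Si](C)(C)Oc1ccc(/C=C/c2cc(O[Si](C)(C)C)c(Br)c(O[Si](C)(C)C)c2)cc1 | intermediate
6 | [2,6-bis(trimethylsilyloxy)-4-{(E)-2-[4-(trimethylsilyloxy)phenyl]ethenyl}phenyl]lithium | C[Si](C)(C)Oc1ccc(/C=C/c2cc(O[Si](C)(C)C)c([Li])c(O[Si](C)(C)C)c2)cc1 | intermediate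
7 | lithium 3-(trimethylsilyloxy)-5-{(E)-2-[4-(trimethylsilyloxy)phenyl]ethenyl}-2-(trimethylsilyl)phenolate | [Li+].C[Si](C)(C)Oc1ccc(/C=C/c2cc([O-])c([Si](C)(C)C)c(O[Si](C)(C)C)c2)cc1 | intermediate
8 | 3-(trimethylsilyloxy)-5-{(E)-2-[4-(trimethylsilyloxy)phenyl]ethenyl}-2-(trimethylsilyl)phenyl trifluoromethanesulfonate | C[Si](C)(C)Oc1ccc(/C=C/c2cc(OS(=O)(=O)C(F)(F)F)c([Si](C)(C)C)c(O[Si](C)(C)C)c2)cc1 | intermediate
9 | (E)-3-hydroxy-5-[2-(4-hydroxyphenyl)ethenyl]-2-(trimethylsilyl)phenyl trifluoromethanesulfonate | Oc1ccc(/C=C/c2cc(O)c([Si](C)(C)C)c(OS(=O)(=O)C(F)(F)F)c2)cc1 | intermediate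
10 | (E)-3-methoxy-5-[2-(4-methoxyphenyl)ethenyl]-2-(trimethylsilyl)phenyl trifluoromethanesulfonate | COc1ccc(/C=C/c2cc(OC)c([Si](C)(C)C)c(OS(=O)(=O)C(F)(F)F)c2)cc1 | intermediate
11 | 3-hydroxy-2-iodo-4-methoxybenzaldehyde | COc1ccc(C=O)c(I)c1O | starting material
12 | 3,4-dihydroxy-2-iodobenzaldehyde | O=Cc1ccc(O)c(O)c1I | intermediate
13 | 4-formyl-3-iodo-1,2-phenylene bis(trifluoromethanesulfonate) | O=Cc1ccc(OS(=O)(=O)C(F)(F)F)c(OS(=O)(=O)C(F)(F)F)c1I | intermediate
14 | diethyl (3,5-dimethoxybenzyl)phosphonate | CCOP(=O)(Cc1cc(OC)cc(OC)c1)OCC | starting material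
15 | (E)-4-[2-(3,5-dimethoxyphenyl)ethenyl]-3-iodo-1,2-phenylene bis(trifluoromethanesulfonate) | COc1cc(/C=C/c2ccc(OS(=O)(=O)C(F)(F)F)c(OS(=O)(=O)C(F)(F)F)c2I)cc(OC)c1 | intermediate
16 | 4-[(2R,3R)-3-(3,5-dimethoxyphenyl)oxiran-2-yl]-3-iodo-1,2-phenylene bis(trifluoromethanesulfonate) | Ic1c([C@H]2O[C@@H]2c2cc(OC)cc(OC)c2)ccc(OS(=O)(=O)C(F)(F)F)c1OS(=O)(=O)C(F)(F)F | intermediate
17 | 2,4-dihydroxybenzaldehyde | O=Cc1ccc(O)cc1O | starting material
18 | 4-formyl-1,3-phenylene bis(trifluoromethanesulfonate) | O=Cc1ccc(OS(=O)(=O)C(F)(F)F)cc1OS(=O)(=O)C(F)(F)F | intermediate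
19 | (E)-4-[2-(3,5-dimethoxyphenyl)ethenyl]-1,3-phenylene bis(trifluoromethanesulfonate) | COc1cc(/C=C/c2ccc(OS(=O)(=O)C(F)(F)F)cc2OS(=O)(=O)C(F)(F)F)cc(OC)c1 | intermediate
20 | 4-[(2R,3R)-3-(3,5-dimethoxyphenyl)oxiran-2-yl]-1,3-phenylene bis(trifluoromethanesulfonate) | FC(F)(F)S(=O)(=O)Oc1ccc([C@H]2O[C@@H]2c2cc(OC)cc(OC)c2)c(OS(=O)(=O)C(F)(F)F)c1 | intermediate
21 | 3-methoxy-5-[(E)-2-(4-methoxyphenyl)ethenyl]benzyne (ring B aryne, 1,2-didehydro) | COc1ccc(/C=C/C2=CC#CC(OC)=C2)cc1 | intermediate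
22 | (2S,3S)-3-(3,5-dimethoxyphenyl)-2-[2-iodo-3,4-bis(trifluoromethanesulfonyloxy)phenyl]-4-methoxy-6-[(E)-2-(4-methoxyphenyl)ethenyl]-2,3-dihydro-1-benzofuran | COc1ccc(/C=C/c2cc(OC)c3c(c2)O[C@H](c2ccc(OS(=O)(=O)C(F)(F)F)c(OS(=O)(=O)C(F)(F)F)c2I)[C@H]3c2cc(OC)cc(OC)c2)cc1 | intermediate
23 | arylmagnesium chloride from 22 (MgCl in place of I) | COc1ccc(/C=C/c2cc(OC)c3c(c2)O[C@H](c2ccc(OS(=O)(=O)C(F)(F)F)c(OS(=O)(=O)C(F)(F)F)c2[Mg]Cl)[C@H]3c2cc(OC)cc(OC)c2)cc1 | intermediate
24 | ring C aryne from 23 (2,3-didehydro, 4-triflyloxy) | COc1ccc(/C=C/c2cc(OC)c3c(c2)O[C@H](C2=CC=C(OS(=O)(=O)C(F)(F)F)C#C2)[C@H]3c2cc(OC)cc(OC)c2)cc1 | intermediate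
25 | protected trimer: (2S,3S)-2-{(2S,3S)-2-[2,4-bis(triflyloxy)phenyl]-3-(3,5-dimethoxyphenyl)-4-(triflyloxy)-2,3-dihydro-1-benzofuran-7-yl}-3-(3,5-dimethoxyphenyl)-4-methoxy-6-[(E)-2-(4-methoxyphenyl)ethenyl]-2,3-dihydro-1-benzofuran | COc1ccc(/C=C/c2cc(OC)c3c(c2)O[C@H](c2ccc(OS(=O)(=O)C(F)(F)F)c4c2O[C@H](c2ccc(OS(=O)(=O)C(F)(F)F)cc2OS(=O)(=O)C(F)(F)F)[C@H]4c2cc(OC)cc(OC)c2)[C@H]3c2cc(OC)cc(OC)c2)cc1 | intermediate
26 | hexaphenol tris(triflate): 25 with all six OMe as OH | Oc1ccc(/C=C/c2cc(O)c3c(c2)O[C@H](c2ccc(OS(=O)(=O)C(F)(F)F)c4c2O[C@H](c2ccc(OS(=O)(=O)C(F)(F)F)cc2OS(=O)(=O)C(F)(F)F)[C@H]4c2cc(O)cc(O)c2)[C@H]3c2cc(O)cc(O)c2)cc1 | intermediate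
27 | Gnetumontanin B | Oc1ccc(/C=C/c2cc(O)c3c(c2)O[C@H](c2ccc(O)c4c2O[C@H](c2ccc(O)cc2O)[C@H]4c2cc(O)cc(O)c2)[C@H]3c2cc(O)cc(O)c2)cc1 | target

**Totals and risks**

Total steps: 15. Longest linear sequence: 8 steps (steps 5, 6, 7, 8, 12, 13, 14, 15; the arm through steps 1–4 is equally long).

Step 12 (proposed new method). The oxiranium may ionise at C2 instead of C3, or the aryl carbanion may be quenched before the C–C bond forms, giving ring-opened aryl ethers; the electron-poor oxirane oxygen may also lose the aryne to fluoride. The fallback builds the same ring by known reactions, sets out from 10 and 13 and returns at 22. Aryne 21 is generated from 10 as before and trapped in a 1,3-dipolar cycloaddition with (Z)-1-(3,5-dimethoxyphenyl)-N-methylmethanimine N-oxide F1 (from 3,5-dimethoxybenzaldehyde and MeNHOH·HCl), oxygen going to C7a as for any 3-alkoxyaryne. This should give racemic 3-(3,5-dimethoxyphenyl)-4-methoxy-6-[(E)-2-(4-methoxyphenyl)ethenyl]-2-methyl-2,3-dihydro-1,2-benzoxazole F2. Zn in AcOH cleaves the N–O bond to racemic 2-[(3,5-dimethoxyphenyl)(methylamino)methyl]-3-methoxy-5-[(E)-2-(4-methoxyphenyl)ethenyl]phenol F3. Separately, NaBH4 reduces 13 to 4-(hydroxymethyl)-3-iodo-1,2-phenylene bis(trifluoromethanesulfonate) F4, which with thiolane and HBF4·OEt2 gives 1-{[2-iodo-3,4-bis(trifluoromethanesulfonyloxy)phenyl]methyl}thiolan-1-ium tetrafluoroborate F5. Warming F3 with F5 and Cs2CO3 in MeCN should release the ortho-quinone methide (loss of methylamine) and the sulfonium ylide, whose [4+1] annulation gives the trans-dihydrobenzofuran as a racemate of 22 and its (2R,3R)-enantiomer F6. Preparative chiral HPLC removes F6 and returns the route to 22.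

Step 13 (proposed new method). The oxirane oxygen may add too slowly at the aryne carbon flanked by the substituted ring carbon, the carbanion may expel the neighbouring triflate before it closes the ring, or the magnesium salts may open the oxirane. The fallback sets out from 22 and 18 and returns at 25. Aryne 24 is generated from 22 as in step 13 and trapped with nitrone F1 to give the ring C benzisoxazoline F7 (mixture of epimers at the new carbon). Zn in AcOH gives aminophenol F8. NaBH4 reduction of 18 gives 4-(hydroxymethyl)-1,3-phenylene bis(trifluoromethanesulfonate) F9, converted with thiolane and HBF4·OEt2 into 1-{[2,4-bis(trifluoromethanesulfonyloxy)phenyl]methyl}thiolan-1-ium tetrafluoroborate F10. The [4+1] annulation of F8 with F10 and Cs2CO3 should give 25 together with its trans (2'R,3'R)-diastereomer F11, which is removed by chromatography.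

Step 8. Epoxidation of the electron-poor, ortho-iodinated stilbene may be sluggish, with competing oxidation at iodine and loss of enantioselectivity. The fallback sets out from 13 and returns at 16 without passing through 15. The known sulfide (2S,5S)-2,5-dimethylthiolane is alkylated with 3,5-dimethoxybenzyl bromide to (2S,5S)-1-[(3,5-dimethoxyphenyl)methyl]-2,5-dimethylthiolan-1-ium bromide F12. Its ylide (Cs2CO3, MeCN, −20 °C → rt) is added to aldehyde 13 in an asymmetric sulfur-ylide epoxidation, which should give the trans-oxirane 16 directly; the (2S,5S)-sulfide is the antipode expected to deliver the (2R,3R)-oxirane.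

**Further compounds**

F1 | step 12 | (Z)-1-(3,5-dimethoxyphenyl)-N-methylmethanimine N-oxide | [O-]/[N+](C)=C\c1cc(OC)cc(OC)c1
F2 | step 12 | racemic 3-(3,5-dimethoxyphenyl)-4-methoxy-6-[(E)-2-(4-methoxyphenyl)ethenyl]-2-methyl-2,3-dihydro-1,2-benzoxazole | COc1ccc(/C=C/c2cc(OC)c3c(c2)ON(C)C3c2cc(OC)cc(OC)c2)cc1
F3 | step 12 | racemic 2-[(3,5-dimethoxyphenyl)(methylamino)methyl]-3-methoxy-5-[(E)-2-(4-methoxyphenyl)ethenyl]phenol | COc1ccc(/C=C/c2cc(OC)c(C(NC)c3cc(OC)cc(OC)c3)c(O)c2)cc1
F4 | step 12 | 4-(hydroxymethyl)-3-iodo-1,2-phenylene bis(trifluoromethanesulfonate) | OCc1ccc(OS(=O)(=O)C(F)(F)F)c(OS(=O)(=O)C(F)(F)F)c1I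
F5 | step 12 | 1-{[2-iodo-3,4-bis(trifluoromethanesulfonyloxy)phenyl]methyl}thiolan-1-ium tetrafluoroborate | F[B-](F)(F)F.Ic1c(C[S+]2CCCC2)ccc(OS(=O)(=O)C(F)(F)F)c1OS(=O)(=O)C(F)(F)F
F6 | step 12 | (2R,3R)-enantiomer of 22 | COc1ccc(/C=C/c2cc(OC)c3c(c2)O[C@@H](c2ccc(OS(=O)(=O)C(F)(F)F)c(OS(=O)(=O)C(F)(F)F)c2I)[C@@H]3c2cc(OC)cc(OC)c2)cc1
F7 | step 13 | ring C benzisoxazoline: (2S,3S)-dihydrobenzofuran of 22 with ring C fused to a 3-(3,5-dimethoxyphenyl)-2-methyl-4-(triflyloxy)-2,3-dihydro-1,2-benzoxazole (7-yl) | COc1ccc(/C=C/c2cc(OC)c3c(c2)O[C@H](c2ccc(OS(=O)(=O)C(F)(F)F)c4c2ON(C)C4c2cc(OC)cc(OC)c2)[C@H]3c2cc(OC)cc(OC)c2)cc1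
F8 | step 13 | aminophenol: ring C as 3-[(3,5-dimethoxyphenyl)(methylamino)methyl]-2-hydroxy-4-(triflyloxy)phenyl on C2 of the (2S,3S)-dihydrobenzofuran | COc1ccc(/C=C/c2cc(OC)c3c(c2)O[C@H](c2ccc(OS(=O)(=O)C(F)(F)F)c(C(NC)c4cc(OC)cc(OC)c4)c2O)[C@H]3c2cc(OC)cc(OC)c2)cc1
F9 | step 13 | 4-(hydroxymethyl)-1,3-phenylene bis(trifluoromethanesulfonate) | OCc1ccc(OS(=O)(=O)C(F)(F)F)cc1OS(=O)(=O)C(F)(F)F
F10 | step 13 | 1-{[2,4-bis(trifluoromethanesulfonyloxy)phenyl]methyl}thiolan-1-ium tetrafluoroborate | F[B-](F)(F)F.FC(F)(F)S(=O)(=O)Oc1ccc(C[S+]2CCCC2)c(OS(=O)(=O)C(F)(F)F)c1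
F11 | step 13 | (2'R,3'R)-diastereomer of 25 | COc1ccc(/C=C/c2cc(OC)c3c(c2)O[C@H](c2ccc(OS(=O)(=O)C(F)(F)F)c4c2O[C@@H](c2ccc(OS(=O)(=O)C(F)(F)F)cc2OS(=O)(=O)C(F)(F)F)[C@@H]4c2cc(OC)cc(OC)c2)[C@H]3c2cc(OC)cc(OC)c2)cc1
F12 | step 8 | (2S,5S)-1-[(3,5-dimethoxyphenyl)methyl]-2,5-dimethylthiolan-1-ium bromide | C[C@H]1CC[C@H](C)[S+]1Cc1cc(OC)cc(OC)c1.[Br-]
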